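**Plan**

Locants: ten-membered ring C1 (epoxide carbon bearing CH3)–C2 (epoxide CH)–C3 (CHOH)–C4(CH3)=C5–C6 (lactone O–CH)–C7 (ring fusion)–C8 (CH–O-angeloyl)–C9–C10; lactone ring B = O6–C6–C7–C11(=C13H2)–C12(=O).
Retrosynthetic cuts, in order: C3–C4 (ten-membered ring to a (Z)-alkenyl iodide and an epoxy aldehyde), the epoxide oxygen at C1/C2, the C8 angelate, C4=C5 (iodo-olefination of a C5 aldehyde), C11–C7 (ring B), C10–C1 (sp3–sp2 coupling).
Enabling feature: C5–C6(O)–C7–C8(O)–C9–C10 is a masked 3-deoxy-D-hexose (C5 = anomeric carbon, O8 = furanose ring oxygen). O6 and C11 are cis across C6–C7, C9 is trans to C11 on that furanose, and C12=O and O8 stand 1,4 across C11–C7. The bond is therefore made by a C7 radical inside the furanose attacking an alkyne tethered to O6 at the lactol level.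
Forward order: glucose-derived furanose, then side chain C10–C1–C3, then ring B by radical 5-exo-dig closure, then furanose opened to the C4 iodide, then angelate, lactone and epoxide, and the ten-membered ring last.
Stereochemistry: C6 and C8 from D-glucose; C7 from the enforced cis fusion of ring B to the furanose; C1/C2 from Sharpless epoxidation; C3 from Felkin–Anh addition in the ring closure; both ring-alkene geometries from (Z)-iodoalkenes coupled with retention.

Key step: step 8

Assumption: the anomeric carbon C5 (while it is an S,O-acetal or hemiacetal) and the tether acetal carbon C12 are carried as epimer mixtures, because both centers are erased later; their SMILES carry no descriptor at these atoms.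

**Route**

Step 1
Reactants: 1 but-2-yn-1-ol
Product: 3 (Z)-3-iodobut-2-en-1-ol, via cyclic sodium alkenylalanate 2 (not isolated)
Conditions: NaAlH2(OCH2CH2OMe)2, THF, 0 °C to rt; then I2, −78 to 0 °C
Reagents that add atoms: iodine (II)
Why: Hydroxyl-directed trans-hydroalumination of the propargylic alcohol places aluminium on the methyl-bearing carbon cis to the CH2O group, and iodinolysis with retention should give the (Z)-iodoalkene (alkyne hydroalumination–iodination).

Step 2
Reactants: 3 (Z)-3-iodobut-2-en-1-ol
Product: 4 tert-butyl{[(Z)-3-iodobut-2-en-1-yl]oxy}diphenylsilane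
Conditions: t-BuPh2SiCl, imidazole, CH2Cl2, rt
Reagents that add atoms: tert-butyl(chloro)diphenylsilane (CC(C)(C)[Si](Cl)(c1ccccc1)c1ccccc1)
Why: Routine silylation of a primary allylic alcohol, the tert-butyldiphenylsilyl ether being chosen because it should survive the Lewis- and Brønsted-acidic steps 6, 7 and 12.

Step 3
Reactants: 5 1,2-O-isopropylidene-α-D-glucofuranose
Product: 6 5,6-dideoxy-1,2-O-isopropylidene-α-D-xylo-hex-5-enofuranose
Conditions: PPh3, I2, imidazole, toluene, 110 °C
Reagents that add atoms: none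
Why: Garegg–Samuelsson deoxygenation of the terminal vicinal diol should give the vinyl group, while the hydroxyl at the future C7 is too hindered for SN2 iodination.

Step 4
Reactants: 6 5,6-dideoxy-1,2-O-isopropylidene-α-D-xylo-hex-5-enofuranose + 4 tert-butyl{[(Z)-3-iodobut-2-en-1-yl]oxy}diphenylsilane
Product: 8 (Z)-9-O-(tert-butyldiphenylsilyl)-5,6,7,8-tetradeoxy-1,2-O-isopropylidene-7-C-methyl-α-D-xylo-non-7-enofuranose, via bis-borylated alkylborane 7 (not isolated)
Conditions: 9-BBN (2.2 equiv), THF, rt; then 4, Pd(dppf)Cl2 (5 mol %), AsPh3, Cs2CO3, DMF/H2O, rt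
Reagents that add atoms: none
Why: Anti-Markovnikov hydroboration of the vinyl group followed by B-alkyl Suzuki–Miyaura coupling, which retains the alkene geometry of the iodide, should forge C10–C1, the second equivalent of borane being taken up by the free hydroxyl and released on aqueous work-up.

Step 5
Reactants: 8 (Z)-9-O-(tert-butyldiphenylsilyl)-5,6,7,8-tetradeoxy-1,2-O-isopropylidene-7-C-methyl-α-D-xylo-non-7-enofuranose
Product: 9 3-O-[(methylsulfanyl)carbonothioyl] derivative of 8
Conditions: NaH, THF, 0 °C; CS2; then MeI, rt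
Reagents that add atoms: carbon disulfide (S=C=S); iodomethane (CI)
Why: Xanthate formation (alkoxide addition to CS2, then S-methylation) turns the C–O bond at the future C7 into a radical precursor of the Barton–McCombie type.

Step 6
Reactants: 9 3-O-[(methylsulfanyl)carbonothioyl] derivative of 8
Product: 10 phenyl (Z)-9-O-(tert-butyldiphenylsilyl)-5,6,7,8-tetradeoxy-7-C-methyl-3-O-[(methylsulfanyl)carbonothioyl]-1-thio-D-xylo-non-7-enofuranoside (anomer mixture)
Conditions: PhSH, BF3·OEt2, CH2Cl2, −20 to 0 °C
Reagents that add atoms: benzenethiol (Sc1ccccc1)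
Why: Lewis-acid thiolysis of the 1,2-O-isopropylidene acetal through the furanosyl oxocarbenium ion should give the thioglycoside, which frees O6 for the tether and masks C5 in a form that can later be unveiled without acid.

Step 7
Reactants: 10 phenyl 1-thiofuranoside with free O6–H
Product: 11 2-O-(1-ethoxyprop-2-yn-1-yl) ether of 10 (acetal epimers)
Conditions: HC≡CCH(OEt)2 (excess), PPTS (cat.), toluene, 60 °C, reduced pressure (EtOH removed)
Reagents that add atoms: 3,3-diethoxyprop-1-yne (C#CC(OCC)OCC)
Why: Acid-catalyzed acetal exchange driven by removal of ethanol should attach C11–C13 as an alkyne on a C12 that is already at the lactol oxidation level (transacetalization).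

Step 8
Reactants: 11 2-O-(1-ethoxyprop-2-yn-1-yl) ether of 10
Product: 14 2-ethoxy-3-methylidene-6-(phenylsulfanyl)-4-[(Z)-5-(tert-butyldiphenylsilyloxy)-3-methylpent-3-en-1-yl]hexahydrofuro[3,4-b]furan (ring B closed as lactol ethyl ether), via C7 radical 12 (not isolated), via exocyclic vinyl radical 13 (not isolated)
Conditions: Bu3SnH (1.3 equiv, syringe pump), AIBN (cat.), benzene, 80 °C, 0.005 M
Reagents that add atoms: none
Why: The tributylstannyl radical adds to the thiocarbonyl sulfur and β-scission of the C7–O bond gives the secondary furanos-3-yl (C7) radical 12, which attacks the internal alkyne carbon C11 of the O6-bound acetal tether; the vinyl radical 13 then takes hydrogen from Bu3SnH to give the exocyclic methylene and carry the chain. The closest known reaction types are the acetal-tethered (Ueno–Stork-type) radical cyclization and the 5-exo-dig closure of furanos-3-yl radicals onto 2-O-propargyl groups. Ring B (O6–C12–C11–C7–C6) closes in the 5-exo-dig mode. The only new permanent stereocenter, C7, is set by the furanose template: two five-membered rings can only be cis-fused, so C11 is delivered on the face that carries O6, which is the face opposite to C9 on C8, and this is the C6/C7/C8 array of the target; the acetal carbon C12 is an inconsequential epimer mixture. The step needs ring closure to outrun direct reduction of 12 (secured by slow addition of the stannane at high dilution) and the tethered alkyne to outcompete the side-chain alkene (attack there would be 5-exo at the fully substituted C1 or 6-endo, both much slower than closure through the three-atom oxygenated tether), and the stannyl radical must choose the thiocarbonyl group over the thioglycoside, which its far higher affinity for C=S secures.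

Step 9
Reactants: 14 ring B lactol ethyl ether fused to the phenyl thiofuranoside
Product: 15 2-ethoxy-4-[(Z)-5-(tert-butyldiphenylsilyloxy)-3-methylpent-3-en-1-yl]-3-methylidenehexahydrofuro[3,4-b]furan-6-ol (C5 lactol)
Conditions: HgCl2, CaCO3, MeCN/H2O, rt
Reagents that add atoms: water (O)
Why: Thiophilic HgCl2-promoted hydrolysis of the S,O-acetal under carbonate buffering should release the C5 lactol while the O,O-acetal at C12 stays intact.

Step 10
Reactants: 15 C5 lactol
Product: 16 (Z)-alkenyl iodide with free C8 hydroxyl: 2-ethoxy-3-methylidenetetrahydrofuran bearing cis at C5 a (Z)-2-iodoprop-1-enyl group and at C4 the (1R)-1-hydroxy-6-(tert-butyldiphenylsilyloxy)-4-methylhex-4-enyl chain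
Conditions: [Ph3PEt]I, n-BuLi, THF, −78 °C; I2, −78 °C; NaN(SiMe3)2, −20 °C; then 15, −78 to −20 °C
Reagents that add atoms: ethyl(triphenyl)phosphonium iodide (CC[P+](c1ccccc1)(c1ccccc1)c1ccccc1.[I-]); iodine (II)
Why: Stork–Zhao-type iodo-Wittig olefination of the lactol through its hydroxy aldehyde tautomer should give the (Z)-2-iodoalkene and free the C8 hydroxyl, and because C12 is still an acetal the C8 alkoxide has no acyl group to attack.

Step 11
Reactants: 16 (Z)-alkenyl iodide with free C8 hydroxyl
Product: 17 C8 angelate of 16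
Conditions: angelic acid, 2,4,6-Cl3C6H2COCl, Et3N, toluene, rt; then 16, 80 °C
Reagents that add atoms: angelic acid, (Z)-2-methylbut-2-enoic acid (C/C=C(/C)C(=O)O)
Why: Yamaguchi-type esterification through the mixed anhydride without a nucleophilic catalyst is the established way to angeloylate a secondary alcohol without Z-to-E isomerization to the tiglate.

Step 12
Reactants: 17 C8 angelate of 16
Product: 18 C12 lactol (2-hydroxy-3-methylidenetetrahydrofuran) of 17
Conditions: AcOH/THF/H2O (3:1:1), 40 °C
Reagents that add atoms: water (O)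
Why: Mild aqueous acid should hydrolyze the cyclic mixed acetal to the lactol under conditions that the silyl ether, the alkenyl iodide and the angelate tolerate.

Step 13
Reactants: 18 C12 lactol
Product: 19 α-methylene-γ-butyrolactone (ring B complete) with C8 angelate, (Z)-alkenyl iodide and silyl ether
Conditions: TEMPO (cat.), PhI(OAc)2, CH2Cl2, rt
Reagents that add atoms: none
Why: Oxoammonium-mediated oxidation of the lactol, the only free hydroxyl in the molecule, should give the α-methylene lactone.

Step 14
Reactants: 19 silyl-protected α-methylene lactone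
Product: 20 (Z)-allylic alcohol (C3–OH free)
Conditions: HF·pyridine, pyridine, THF, 0 °C to rt
Reagents that add atoms: none
Why: Fluoride-mediated cleavage of the silyl ether under non-basic conditions should spare the Michael-acceptor lactone and the angelate.

Step 15
Reactants: 20 (Z)-allylic alcohol
Product: 21 (1S,2R)-epoxy alcohol
Conditions: t-BuOOH, Ti(OiPr)4 (cat.), D-(−)-diisopropyl tartrate (cat.), 4 Å molecular sieves, CH2Cl2, −20 °C
Reagents that add atoms: tert-butyl hydroperoxide (CC(C)(C)OO)
Why: Sharpless asymmetric epoxidation of the (Z)-trisubstituted allylic alcohol under reagent control by the D-(−)-tartrate should deliver the cis-epoxide with the 1S,2R configuration, and the three electron-poor alkenes do not react.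

Step 16
Reactants: 21 (1S,2R)-epoxy alcohol
Product: 22 epoxy aldehyde (C3 = CHO)
Conditions: Dess–Martin periodinane, pyridine, CH2Cl2, 0 °C
Reagents that add atoms: none
Why: Buffered Dess–Martin oxidation should convert the primary epoxy alcohol into the epoxy aldehyde without epimerization or epoxide opening.

Step 17
Reactants: 22 epoxy aldehyde
Product: 24 CNP0500828.1 (target), via alkenylchromium dichloride 23 (not isolated)
Conditions: CrCl2 (excess), NiCl2 (cat.), DMSO/THF, rt, 0.002 M
Reagents that add atoms: none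
Why: Nozaki–Hiyama–Kishi reaction, in which nickel-catalyzed formation of the alkenylchromium species retains the (Z)-geometry and intramolecular addition to the aldehyde should close the ten-membered ring, the C3 carbinol arising by Felkin–Anh attack anti to the epoxide C–O bond (3R).

**Compound list**

1 | but-2-yn-1-ol | CC#CCO | starting material
2 | sodium 2,2-bis(2-methoxyethoxy)-4-methyl-2,5-dihydro-1,2-oxaluminol-2-uide (cyclic alkenylalanate) | CC1=CCO[Al-]1(OCCOC)OCCOC.[Na+] | intermediate (not isolated)
3 | (Z)-3-iodobut-2-en-1-ol | C/C(I)=C/CO | intermediate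
4 | tert-butyl{[(Z)-3-iodobut-2-en-1-yl]oxy}diphenylsilane | C/C(I)=C/CO[Si](c1ccccc1)(c1ccccc1)C(C)(C)C | intermediate
5 | 1,2-O-isopropylidene-α-D-glucofuranose | CC1(C)O[C@H]2[C@@H](O1)O[C@H]([C@H](O)CO)[C@@H]2O | starting material
6 | 5,6-dideoxy-1,2-O-isopropylidene-α-D-xylo-hex-5-enofuranose | CC1(C)O[C@H]2[C@@H](O1)O[C@H](C=C)[C@@H]2O | intermediate
7 | 3-O,6-C-bis(9-borabicyclo[3.3.1]nonan-9-yl)-5,6-dideoxy-1,2-O-isopropylidene-α-D-xylo-hexofuranose | CC1(C)O[C@H]2[C@@H](O1)O[C@H](CCB3C4CCCC3CCC4)[C@@H]2OB3C4CCCC3CCC4 | intermediate (not isolated)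
8 | (Z)-9-O-(tert-butyldiphenylsilyl)-5,6,7,8-tetradeoxy-1,2-O-isopropylidene-7-C-methyl-α-D-xylo-non-7-enofuranose | CC1(C)O[C@H]2[C@@H](O1)O[C@H](CC/C(C)=C\CO[Si](c3ccccc3)(c3ccccc3)C(C)(C)C)[C@@H]2O | intermediate
9 | 3-O-[(methylsulfanyl)carbonothioyl] derivative of 8 | CC1(C)O[C@H]2[C@@H](O1)O[C@H](CC/C(C)=C\CO[Si](c3ccccc3)(c3ccccc3)C(C)(C)C)[C@@H]2OC(=S)SC | intermediate
10 | phenyl (Z)-9-O-(tert-butyldiphenylsilyl)-5,6,7,8-tetradeoxy-7-C-methyl-3-O-[(methylsulfanyl)carbonothioyl]-1-thio-D-xylo-non-7-enofuranoside (anomer mixture, O6–H free) | O[C@H]1C(Sc2ccccc2)O[C@H](CC/C(C)=C\CO[Si](c2ccccc2)(c2ccccc2)C(C)(C)C)[C@@H]1OC(=S)SC | intermediate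
11 | 2-O-(1-ethoxyprop-2-yn-1-yl) ether of 10 (acetal epimers) | C#CC(OCC)O[C@H]1C(Sc2ccccc2)O[C@H](CC/C(C)=C\CO[Si](c2ccccc2)(c2ccccc2)C(C)(C)C)[C@@H]1OC(=S)SC | intermediate
12 | secondary radical at C7 (sugar C3) formed from 11 by loss of the xanthate | C#CC(OCC)O[C@H]1C(Sc2ccccc2)O[C@H](CC/C(C)=C\CO[Si](c2ccccc2)(c2ccccc2)C(C)(C)C)[CH]1 | intermediate (not isolated)
13 | exocyclic vinyl radical (C13) after 5-exo-dig ring closure | [CH]=C1C(OCC)O[C@H]2C(Sc3ccccc3)O[C@H](CC/C(C)=C\CO[Si](c3ccccc3)(c3ccccc3)C(C)(C)C)[C@@H]12 | intermediate (not isolated)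
14 | 2-ethoxy-3-methylidene-6-(phenylsulfanyl)-4-[(Z)-5-(tert-butyldiphenylsilyloxy)-3-methylpent-3-en-1-yl]hexahydrofuro[3,4-b]furan (cis-fused; side chain at C4 trans to C3; C6, C7, C8 of the target set) | C=C1C(OCC)O[C@H]2C(Sc3ccccc3)O[C@H](CC/C(C)=C\CO[Si](c3ccccc3)(c3ccccc3)C(C)(C)C)[C@@H]12 | intermediate
15 | 2-ethoxy-4-[(Z)-5-(tert-butyldiphenylsilyloxy)-3-methylpent-3-en-1-yl]-3-methylidenehexahydrofuro[3,4-b]furan-6-ol (C5 lactol) | C=C1C(OCC)O[C@H]2C(O)O[C@H](CC/C(C)=C\CO[Si](c3ccccc3)(c3ccccc3)C(C)(C)C)[C@@H]12 | intermediate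
16 | 2-ethoxy-3-methylidenetetrahydrofuran with cis substituents: (Z)-2-iodoprop-1-enyl at C5 and (1R,4Z)-1-hydroxy-6-(tert-butyldiphenylsilyloxy)-4-methylhex-4-enyl at C4 | C=C1C(OCC)O[C@@H](/C=C(/C)I)[C@H]1[C@H](O)CC/C(C)=C\CO[Si](c2ccccc2)(c2ccccc2)C(C)(C)C | intermediate
17 | C8 (Z)-2-methylbut-2-enoate (angelate) of 16 | C=C1C(OCC)O[C@@H](/C=C(/C)I)[C@H]1[C@H](OC(=O)/C(C)=C\C)CC/C(C)=C\CO[Si](c2ccccc2)(c2ccccc2)C(C)(C)C | intermediate
18 | C12 lactol of 17 (2-hydroxy-3-methylidenetetrahydrofuran) | C=C1C(O)O[C@@H](/C=C(/C)I)[C@H]1[C@H](OC(=O)/C(C)=C\C)CC/C(C)=C\CO[Si](c2ccccc2)(c2ccccc2)C(C)(C)C | intermediate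
19 | cis-4,5-disubstituted 3-methylidenedihydrofuran-2(3H)-one: C5 (Z)-2-iodoprop-1-enyl, C4 (1R,4Z)-1-angeloyloxy-6-(tert-butyldiphenylsilyloxy)-4-methylhex-4-enyl | C=C1C(=O)O[C@@H](/C=C(/C)I)[C@H]1[C@H](OC(=O)/C(C)=C\C)CC/C(C)=C\CO[Si](c2ccccc2)(c2ccccc2)C(C)(C)C | intermediate
20 | desilylated 19 ((Z)-allylic alcohol, C3–OH) | C=C1C(=O)O[C@@H](/C=C(/C)I)[C@H]1[C@H](OC(=O)/C(C)=C\C)CC/C(C)=C\CO | intermediate
21 | epoxy alcohol: side chain of 20 ending in (2S,3R)-3-(hydroxymethyl)-2-methyloxiran-2-yl | C=C1C(=O)O[C@@H](/C=C(/C)I)[C@H]1[C@H](OC(=O)/C(C)=C\C)CC[C@]2(C)O[C@@H]2CO | intermediate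
22 | epoxy aldehyde: side chain ending in (2S,3S)-3-formyl-2-methyloxiran-2-yl | C=C1C(=O)O[C@@H](/C=C(/C)I)[C@H]1[C@H](OC(=O)/C(C)=C\C)CC[C@]2(C)O[C@@H]2C=O | intermediate
23 | alkenylchromium dichloride formed from 22 at C4 | C=C1C(=O)O[C@@H](/C=C(/C)[Cr](Cl)Cl)[C@H]1[C@H](OC(=O)/C(C)=C\C)CC[C@]2(C)O[C@@H]2C=O | intermediate (not isolated)
24 | CNP0500828.1 | C=C1C(=O)O[C@H]2/C=C(/C)[C@@H](O)[C@H]3O[C@@]3(C)CC[C@@H](OC(=O)/C(C)=C\C)[C@@H]12 | target

**Step count and risks**

Total step count: 17. Longest linear sequence: 16 steps (1 to 24 through steps 1, 2 and 4–17; the sugar branch from 5 is 15 steps).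

Steps most likely to fail, most critical first:

Step 17. The ring closure must run at high dilution and may show incomplete facial control at the aldehyde carbon, giving both C3 epimers. The fallback sets out from 22: the chromium-mediated closure is run as before and accepted as a mixture of 24 and the C3 epimer of 24 F1. The mixture is oxidized with Dess–Martin periodinane (pyridine, CH2Cl2) to the ten-membered epoxy enone F2. The C3 carbinol is then made by reagent-controlled 1,2-reduction of the ketone (CBS oxazaborolidine with catecholborane at low temperature, the catalyst enantiomer chosen to match, or NaBH4/CeCl3 as the substrate-controlled variant), which comes back to 24. The stereocenter is thus set by ketone reduction and no longer by the C–C bond formation.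

Step 10. The basic and thermally fragile iodo-ylide may be consumed by the lactol hydroxyl, and the Z-selectivity may erode. The fallback sets out from 15: dibromomethylenation with Ph3P=CBr2 (from [Ph3PCHBr2]Br and KOt-Bu, THF) should give the 1,1-dibromoalkene F3. Palladium-catalyzed monomethylation (MeZnCl, Pd(DPEphos)Cl2 (cat.), THF), which replaces the bromide trans to C6, should give the (Z)-2-bromoalkene F4. Halide exchange with retention (NaI, CuI (cat.), N,N′-dimethylethylenediamine, dioxane, 110 °C) comes back to 16. The alkene geometry then comes from a stereoselective cross-coupling on a gem-dihalide and not from a Wittig transition state.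

Step 7. Acetal exchange at an alkynyl acetal is slow because the oxocarbenium ion is destabilized by the alkyne, so scrambling at the anomeric S,O-acetal or double exchange may compete. The fallback sets out from 10: 3-chloro-3-ethoxyprop-1-yne F5 is prepared from 3,3-diethoxyprop-1-yne with acetyl chloride and ZnBr2 (cat.) and used to alkylate the O6 hydroxyl of 10 under basic conditions (i-Pr2NEt, CH2Cl2, 0 °C), which comes back to 11 without any acid.

Further compounds
F1 | step 17 | C3 epimer of 24 | C=C1C(=O)O[C@H]2/C=C(/C)[C@H](O)[C@H]3O[C@@]3(C)CC[C@@H](OC(=O)/C(C)=C\C)[C@@H]12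
F2 | step 17 | ten-membered epoxy enone (C3 ketone of 24) | C=C1C(=O)O[C@H]2/C=C(/C)C(=O)[C@H]3O[C@@]3(C)CC[C@@H](OC(=O)/C(C)=C\C)[C@@H]12
F3 | step 10 | 1,1-dibromoalkene analogue of 16 (C5=CBr2) | C=C1C(OCC)O[C@@H](C=C(Br)Br)[C@H]1[C@H](O)CC/C(C)=C\CO[Si](c2ccccc2)(c2ccccc2)C(C)(C)C
F4 | step 10 | (Z)-2-bromoprop-1-enyl analogue of 16 | C=C1C(OCC)O[C@@H](/C=C(/C)Br)[C@H]1[C@H](O)CC/C(C)=C\CO[Si](c2ccccc2)(c2ccccc2)C(C)(C)C
F5 | step 7 | 3-chloro-3-ethoxyprop-1-yne | C#CC(Cl)OCC
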